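Target gained per starting material lost is the ratio worth hunting here: it should turn two readings into a whole row. You have two earlier runs and five flasks to forecast:

| flask | starting material | other conformer | protic impurity | remark | time |
|---|---|---|---|---|---|
| epsilon | 0.18 M | 0.13 equiv | 0.036 M | run made earlier |  |
| gamma | 0.18 M | 1.8 equiv | 0.036 M | run made earlier |  |
| maple | 0.18 M | 0.100 equiv | 0.0360 M |  | 20 min |
| cedar | 0.18 M | 0.200 equiv | 0.0360 M |  | 20 min |
| elm | 0.18 M | 0.400 equiv | 0.0360 M |  | 20 min |
| alder | 0.18 M | 0.800 equiv | 0.0360 M |  | 20 min |
| oak | 0.18 M | 1.50 equiv | 0.0360 M |  | 20 min |

| run | time / min | target / % | starting material / % |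
|---|---|---|---|
| epsilon | 1.50 | 19.6 | 57.0 |
| epsilon | 3.00 | 33.8 | 36.1 |
| epsilon | 6.00 | 44.6 | 14.0 |
| epsilon | 10.0 | 54.3 | 2.9 |
| epsilon | 20.0 | 53.6 | 0 |
| gamma | 1.50 | 12.5 | 34.8 |
| gamma | 3.00 | 19.6 | 21.2 |
| gamma | 6.00 | 26.7 | 7.3 |
| gamma | 10.0 | 31.8 | 2.4 |
| gamma | 20.0 | 32.4 | 0.5 |

(each reading ± 1 percentage point)

- "hardly changes" means that all values lie within two and a half points (for a concentration: within two and a half percent of the largest)

* amount of target at the end, in percent of the starting material and other conformer together charged for maple, cedar, elm, alder, oak, in this order
* the shape of the row from first to last (rises, then falls / falls all the way / falls, then rises / hardly changes / rises all the way)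

Both runs have stopped by 20.0 min, where starting material reads 0% in epsilon and 0.5% in gamma, so their last readings are end values. The percentages count both charged conformers, so first rebase them on the starting material charged: multiply by one plus x, where x is the equivalents of other conformer. Epsilon gives 60.6% and gamma 90.7%. With the protic impurity fixed at 0.0360 M, draw a straight line through these two points. Its slope b, the target per other conformer charged, is 0.181. Its intercept s, the target per starting material charged, is 0.582.

The second way stays inside one run. In gamma at 1.50 min, starting material and target together already make 132% of the starting material charged, so some other conformer has turned into starting material by then. If that passage is over by the first reading, s is also target gained per starting material lost afterwards. From 1.50 min to 10.0 min that ratio reads 0.641 in epsilon and 0.596 in gamma. These rest on differences of 54 percentage points and 32 points with a scatter of 1 point per reading, so their second digit is soft. They sit a little above the intercept, but they use different readings and land close to it, so I keep s.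

Back on the asked basis, the yield is (s + b x) over (one + x). My row is 54.6%, 51.5%, 46.7%, 40.4%, 34.1%. It falls from end to end, because each added other conformer brings less target than s.

The forecast, 0.50 points above mine in maple, reads 55.1%, 52%, 47%, 40.4%, 33.9%, falls all the way, on the grounds that “Absolute target rises, but the percent falls throughout because the denominator grows faster.”

The flasks give 54.7%, 51.7%, 46.9%, 40.6%, 34.4%: falls all the way.

    starting material ⇌ other conformer (K = 0.100, k = 0.00328 /s)
    starting material → target (k = 0.00314 /s)
    other conformer → isomer of the product (k = 0.0656 /s)
    other conformer ⇌ third conformer (K = 3.17, k = 0.00353 /s)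
    third conformer → third product (k = 0.0375 /s)
    other conformer + protic impurity → quenched substrate (k = 0.0418 /M/s)

Put into oak, s and b give 34.1% beside the flask's 34.4%, and put into maple they give 54.6% beside 54.7%. In maple at 2.17 min, starting material goes to target at 0.96 of the forward rate of its loss to other conformer. Other conformer goes on to isomer of the product 2.00 times as fast as it returns to starting material, and oak at 20.0 min holds 34.4% target against 61.0% isomer of the product.

The numbers in the tables were computed with made-up constants, and the scatter is random.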